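**Retrosynthetic overview**
1. 35 ⇐ 34: the last step is a ring-closing metathesis across C5=C6 that closes the 10-membered ring (Z alkene); butenolide and cyclohexene are already in place.
2. 34 ⇐ aldehyde 25 (fragment A) + γ-vinyl butenolide triflate 33 (fragment B): Felkin-controlled Nozaki–Hiyama–Kishi coupling forms C8–C9 and sets C9.
3. 25 ⇐ acyclic triene 22 (RCM gives the cyclohexene) ⇐ ester 11: C14 by Brown allylation, quaternary C1 by Fráter–Seebach methylation, C10 by dianionic Ireland–Claisen rearrangement.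
4. 11 ⇐ hydroxy acid 10 (C2 from ethyl (S)-4-chloro-3-hydroxybutanoate) + Z-allylic alcohol 6 (fragment C, from (Z)-butenediol).
5. 33 ⇐ (S)-α-hydroxy-γ-butyrolactone 26 (C7) by Dieckmann tetronic acid synthesis. Ring order: butenolide (in B), cyclohexene (step 16), 10-membered ring (step 26).

Assumption: atom labels follow briarane numbering (C1 quaternary, C2 butanoyloxy, C5=C6, C7 lactone CH–O, C8=C17, C9 carbinol, C10 ring-fusion CH, C11=C12, C14 acetoxy, C18 lactone C=O); the SMILES is read as 1S,2R,5Z,7S,9R,10S,14S.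

**Fragment C (steps 1–4)**

Step 1
Reactants: 1 (Z)-but-2-ene-1,4-diol
Product: 2 (Z)-1,4-bis[(4-methoxybenzyl)oxy]but-2-ene
Conditions: NaH (2.2 equiv), 4-MeOC6H4CH2Cl (2.1 equiv), Bu4NI (cat.), THF/DMF, 0 °C to rt
Reagents that add atoms: 4-methoxybenzyl chloride, COc1ccc(CCl)cc1
Why: Williamson etherification of both primary allylic alkoxides installs the p-methoxybenzyl (PMB) ether that later carries O–C9.

Step 2
Reactants: 2 (Z)-1,4-bis[(4-methoxybenzyl)oxy]but-2-ene
Product: 4 [(4-methoxybenzyl)oxy]acetaldehyde, via secondary ozonide 3 (not isolated)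
Conditions: O3, CH2Cl2, −78 °C (stopped at first blue tinge); then Me2S, −78 °C to rt
Reagents that add atoms: ozone, [O-][O+]=O
Why: Ozonolysis (Criegee mechanism) with reductive work-up cleaves the symmetrical alkene into two molecules of aldehyde; the anisyl rings survive because ozone is not used in excess.

Step 3
Reactants: 4 [(4-methoxybenzyl)oxy]acetaldehyde
Product: 5 ethyl (2Z)-4-[(4-methoxybenzyl)oxy]-2-methylbut-2-enoate
Conditions: (CF3CH2O)2P(O)CH(CH3)CO2Et, KN(SiMe3)2, 18-crown-6, THF, −78 °C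
Reagents that add atoms: ethyl 2-[bis(2,2,2-trifluoroethoxy)phosphoryl]propanoate, CCOC(=O)C(C)P(=O)(OCC(F)(F)F)OCC(F)(F)F
Why: Still–Gennari variant of the Horner–Wadsworth–Emmons olefination; fast elimination from the kinetic adduct gives the Z trisubstituted enoate.

Step 4
Reactants: 5 ethyl (2Z)-4-[(4-methoxybenzyl)oxy]-2-methylbut-2-enoate
Product: 6 (2Z)-4-[(4-methoxybenzyl)oxy]-2-methylbut-2-en-1-ol
Conditions: i-Bu2AlH (2.3 equiv), CH2Cl2, −78 °C; aq. KNaC4H4O6
Reagents that add atoms: none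
Why: 1,2-Reduction of the conjugated ester by the aluminium hydride gives the allylic alcohol without touching the Z alkene.

**Fragment A (steps 5–18)**

Step 5
Reactants: 7 ethyl (3S)-4-chloro-3-hydroxybutanoate
Product: 8 ethyl [(2S)-oxiran-2-yl]acetate
Conditions: Ag2O (1.2 equiv), MeCN, 60 °C, dark
Reagents that add atoms: none
Why: Silver-assisted intramolecular Williamson closure; the C–O bond at the stereocentre is not broken, so configuration is retained.

Step 6
Reactants: 8 ethyl [(2S)-oxiran-2-yl]acetate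
Product: 9 ethyl (3R)-3-hydroxy-6-methylhept-6-enoate
Conditions: CH2=C(CH3)CH2MgCl (1.5 equiv, slow addition), CuI (10 mol %), THF, −78 to −40 °C; aq. NH4Cl
Reagents that add atoms: 2-methylallylmagnesium chloride, CC(=C)C[Mg]Cl
Why: Copper-catalysed SN2 opening of the epoxide at its terminal carbon outruns ester addition at low temperature and leaves the carbinol centre (future C2) untouched.

Step 7
Reactants: 9 ethyl (3R)-3-hydroxy-6-methylhept-6-enoate
Product: 10 (3R)-3-hydroxy-6-methylhept-6-enoic acid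
Conditions: LiOH·H2O, THF/H2O, 0 °C to rt; then 1 M HCl
Reagents that add atoms: lithium hydroxide, [Li+].[OH-]
Why: Mild saponification of the ethyl ester; no retro-aldol or elimination occurs at 0 °C.

Step 8
Reactants: 10 (3R)-3-hydroxy-6-methylhept-6-enoic acid; 6 (2Z)-4-[(4-methoxybenzyl)oxy]-2-methylbut-2-en-1-ol
Product: 11 (2Z)-4-[(4-methoxybenzyl)oxy]-2-methylbut-2-en-1-yl (3R)-3-hydroxy-6-methylhept-6-enoate
Conditions: EDC·HCl, DMAP (cat.), CH2Cl2, 0 °C to rt
Reagents that add atoms: none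
Why: Steglich-type carbodiimide esterification; the primary allylic alcohol 6 reacts much faster than the secondary β-hydroxyl of 10.

Step 9
Reactants: 11 (2Z)-4-[(4-methoxybenzyl)oxy]-2-methylbut-2-en-1-yl (3R)-3-hydroxy-6-methylhept-6-enoate
Product: 14 methyl (2R,3R)-3-hydroxy-2-{(2R)-1-[(4-methoxybenzyl)oxy]-3-methylbut-3-en-2-yl}-6-methylhept-6-enoate, via dilithium alkoxide-enolate 12 (not isolated), via Claisen acid 13 (not isolated)
Conditions: LiN(i-Pr)2 (2.6 equiv), THF, −78 °C, then 20 to 45 °C; 1 M HCl work-up; crude acid, Me3SiCHN2, PhMe/MeOH, 0 °C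
Reagents that add atoms: (trimethylsilyl)diazomethane, C[Si](C)(C)C=[N+]=[N-]
Why: Dianionic Ireland–Claisen rearrangement: the lithium alkoxide chelates the enolate oxygen, the [3,3] shift runs through a chair on the enolate face anti to the C3 chain, and the Z alkene (CH2OPMB axial) then sets C10 as needed; the crude acid is esterified without purification.

Step 10
Reactants: 14 methyl (2R,3R)-3-hydroxy-2-{(2R)-1-[(4-methoxybenzyl)oxy]-3-methylbut-3-en-2-yl}-6-methylhept-6-enoate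
Product: 16 methyl (2S,3R)-3-hydroxy-2-{(2S)-1-[(4-methoxybenzyl)oxy]-3-methylbut-3-en-2-yl}-2,6-dimethylhept-6-enoate, via dilithium alkoxide-enolate 15 (not isolated)
Conditions: LiN(i-Pr)2 (2.5 equiv), THF, −78 to −20 °C; MeI (3 equiv), DMPU, −78 to 0 °C
Reagents that add atoms: iodomethane, CI
Why: Fráter–Seebach alkylation: in the chelated dianion MeI attacks anti to the C3 chain on the carbinol carbon, so methyl takes the face the C10 unit entered on in step 9 and the quaternary C1 has the target configuration.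

Step 11
Reactants: 16 methyl (2S,3R)-3-hydroxy-2-{(2S)-1-[(4-methoxybenzyl)oxy]-3-methylbut-3-en-2-yl}-2,6-dimethylhept-6-enoate
Product: 17 (2R,3R)-2-{(2S)-1-[(4-methoxybenzyl)oxy]-3-methylbut-3-en-2-yl}-2,6-dimethylhept-6-ene-1,3-diol
Conditions: LiAlH4, THF, 0 °C to rt
Reagents that add atoms: none
Why: Hydride reduction of the hindered ester to the neopentyl primary alcohol (future C14); no stereocentre is affected.

Step 12
Reactants: 17 (2R,3R)-2-{(2S)-1-[(4-methoxybenzyl)oxy]-3-methylbut-3-en-2-yl}-2,6-dimethylhept-6-ene-1,3-diol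
Product: 18 (2S,3R)-3-hydroxy-2-{(2S)-1-[(4-methoxybenzyl)oxy]-3-methylbut-3-en-2-yl}-2,6-dimethylhept-6-enal
Conditions: TEMPO (10 mol %), PhI(OAc)2 (1.1 equiv), CH2Cl2, rt
Reagents that add atoms: none
Why: Oxoammonium (TEMPO) oxidation is selective for the primary alcohol over the hindered secondary one, and the aldehyde has no α-hydrogen to epimerise.

Step 13
Reactants: 18 (2S,3R)-3-hydroxy-2-{(2S)-1-[(4-methoxybenzyl)oxy]-3-methylbut-3-en-2-yl}-2,6-dimethylhept-6-enal
Product: 19 (2S,3R)-2-{(2S)-1-[(4-methoxybenzyl)oxy]-3-methylbut-3-en-2-yl}-2,6-dimethyl-1-oxohept-6-en-3-yl butanoate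
Conditions: (n-PrCO)2O, Et3N, DMAP (cat.), CH2Cl2, 0 °C to rt
Reagents that add atoms: butanoic anhydride, CCCC(=O)OC(=O)CCC
Why: DMAP-catalysed acylation puts the final C2 butanoate on; the non-enolisable aldehyde tolerates the amine base.

Step 14
Reactants: 19 (2S,3R)-2-{(2S)-1-[(4-methoxybenzyl)oxy]-3-methylbut-3-en-2-yl}-2,6-dimethyl-1-oxohept-6-en-3-yl butanoate
Product: 21 (4S,5R,6R)-4-hydroxy-5-{(2S)-1-[(4-methoxybenzyl)oxy]-3-methylbut-3-en-2-yl}-5,9-dimethyldeca-1,9-dien-6-yl butanoate, via diisopinocampheylborinate 20 (not isolated)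
Conditions: (−)-Ipc2B(CH2CH=CH2) [from (−)-Ipc2BOMe and CH2=CHCH2MgBr, Et2O, 0 °C], Et2O, −78 to −40 °C; then pH 7 buffer, 30 % H2O2, MeOH, 0 °C
Reagents that add atoms: allylmagnesium bromide, C=CC[Mg]Br (transferred through (−)-B-allyldiisopinocampheylborane)
Why: Brown asymmetric allylboration through a closed chair transition state; the (+)-α-pinene-derived reagent gives the S carbinol with aldehydes whose substituent outranks allyl, which is 14S here, and buffered work-up limits butanoate migration.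

Step 15
Reactants: 21 (4S,5R,6R)-4-hydroxy-5-{(2S)-1-[(4-methoxybenzyl)oxy]-3-methylbut-3-en-2-yl}-5,9-dimethyldeca-1,9-dien-6-yl butanoate
Product: 22 (4S,5S,6R)-4-acetoxy-5-{(2S)-1-[(4-methoxybenzyl)oxy]-3-methylbut-3-en-2-yl}-5,9-dimethyldeca-1,9-dien-6-yl butanoate
Conditions: Ac2O, pyridine, DMAP (cat.), CH2Cl2, 0 °C to rt
Reagents that add atoms: acetic anhydride, CC(=O)OC(C)=O
Why: Direct acetylation of the new C14 hydroxyl gives the final acetate before any acyl shuffling between the 1,3-related oxygens can occur.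

Step 16
Reactants: 22 (4S,5S,6R)-4-acetoxy-5-{(2S)-1-[(4-methoxybenzyl)oxy]-3-methylbut-3-en-2-yl}-5,9-dimethyldeca-1,9-dien-6-yl butanoate
Product: 23 (1R)-1-[(1S,2S,6S)-6-acetoxy-2-{[(4-methoxybenzyl)oxy]methyl}-1,3-dimethylcyclohex-3-en-1-yl]-5-methylhex-5-en-1-yl butanoate
Conditions: second-generation Grubbs catalyst (H2IMes)(PCy3)Cl2Ru=CHPh (5 mol %), CH2Cl2 (5 mM), 40 °C
Reagents that add atoms: none
Why: Ring-closing metathesis of the allyl group with the adjacent isopropenyl group gives the six-membered ring with the C11=C12 alkene; the 8-membered closure onto the C5 isopropenyl group is far slower.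

Step 17
Reactants: 23 (1R)-1-[(1S,2S,6S)-6-acetoxy-2-{[(4-methoxybenzyl)oxy]methyl}-1,3-dimethylcyclohex-3-en-1-yl]-5-methylhex-5-en-1-yl butanoate
Product: 24 (1R)-1-[(1S,2S,6S)-6-acetoxy-2-(hydroxymethyl)-1,3-dimethylcyclohex-3-en-1-yl]-5-methylhex-5-en-1-yl butanoate
Conditions: DDQ (1.3 equiv), CH2Cl2/pH 7 phosphate buffer 10:1, 0 °C
Reagents that add atoms: none
Why: Oxidative PMB ether cleavage (hydride abstraction, hydrolysis) is neutral, so both esters and the alkenes survive.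

Step 18
Reactants: 24 (1R)-1-[(1S,2S,6S)-6-acetoxy-2-(hydroxymethyl)-1,3-dimethylcyclohex-3-en-1-yl]-5-methylhex-5-en-1-yl butanoate
Product: 25 (1R)-1-[(1S,2S,6S)-6-acetoxy-2-formyl-1,3-dimethylcyclohex-3-en-1-yl]-5-methylhex-5-en-1-yl butanoate
Conditions: Dess–Martin periodinane, NaHCO3, CH2Cl2, 0 °C; used crude
Reagents that add atoms: none
Why: Dess–Martin oxidation under buffered conditions gives the β,γ-unsaturated aldehyde without epimerising C10 or moving the alkene into conjugation.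

**Fragment B (steps 19–24)**

Step 19
Reactants: 26 (3S)-3-hydroxyoxolan-2-one
Product: 27 (2S)-2-hydroxy-4-(phenylselanyl)butanoic acid
Conditions: PhSeNa [from (PhSe)2 and NaH, THF, 65 °C]; then 26, DMF, 80 °C; then 1 M HCl
Reagents that add atoms: diphenyl diselenide, c1ccc(cc1)[Se][Se]c1ccccc1
Why: SN2 opening of the lactone at its O–CH2 carbon by the soft selenolate; the stereocentre is not involved, and the selenide is a masked vinyl group.

Step 20
Reactants: 27 (2S)-2-hydroxy-4-(phenylselanyl)butanoic acid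
Product: 28 methyl (2S)-2-hydroxy-4-(phenylselanyl)butanoate
Conditions: MeOH, H2SO4 (cat.), 40 °C
Reagents that add atoms: methanol, CO
Why: Fischer esterification; with selenium in place of the ring oxygen the acid cannot relactonise.

Step 21
Reactants: 28 methyl (2S)-2-hydroxy-4-(phenylselanyl)butanoate
Product: 29 methyl (2S)-4-(phenylselanyl)-2-(propanoyloxy)butanoate
Conditions: EtCOCl, pyridine, DMAP (cat.), CH2Cl2, 0 °C
Reagents that add atoms: propanoyl chloride, CCC(Cl)=O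
Why: O-acylation supplies C17, C18 and the C19 methyl of the butenolide.

Step 22
Reactants: 29 methyl (2S)-4-(phenylselanyl)-2-(propanoyloxy)butanoate
Product: 30 (5S)-4-hydroxy-3-methyl-5-[2-(phenylselanyl)ethyl]furan-2(5H)-one
Conditions: LiN(SiMe3)2 (2.2 equiv), THF, −78 to 0 °C; then 1 M HCl
Reagents that add atoms: none
Why: Lacey–Dieckmann cyclisation: the propanoate enolate attacks the methyl ester and the product is held as its tetronate anion, which protects the C7 centre from the base.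

Step 23
Reactants: 30 (5S)-4-hydroxy-3-methyl-5-[2-(phenylselanyl)ethyl]furan-2(5H)-one
Product: 31 (2S)-4-methyl-5-oxo-2-[2-(phenylselanyl)ethyl]-2,5-dihydrofuran-3-yl trifluoromethanesulfonate
Conditions: (CF3SO2)2O (1.05 equiv), i-Pr2NEt, CH2Cl2, −78 °C
Reagents that add atoms: trifluoromethanesulfonic anhydride, O=S(=O)(OS(=O)(=O)C(F)(F)F)C(F)(F)F
Why: O-sulfonylation of the vinylogous acid gives the enol triflate that serves as the C8 coupling handle.

Step 24
Reactants: 31 (2S)-4-methyl-5-oxo-2-[2-(phenylselanyl)ethyl]-2,5-dihydrofuran-3-yl trifluoromethanesulfonate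
Product: 33 (2S)-4-methyl-5-oxo-2-vinyl-2,5-dihydrofuran-3-yl trifluoromethanesulfonate, via selenoxide 32 (not isolated)
Conditions: 30 % H2O2, THF, 0 °C to rt
Reagents that add atoms: none
Why: Selenide oxidation and syn-elimination of the selenoxide reveal the C6 vinyl group without base, so the acidic γ-stereocentre C7 is not racemised.

**Coupling and ring closure (steps 25–26)**

Step 25
Reactants: 25 (1R)-1-[(1S,2S,6S)-6-acetoxy-2-formyl-1,3-dimethylcyclohex-3-en-1-yl]-5-methylhex-5-en-1-yl butanoate; 33 (2S)-4-methyl-5-oxo-2-vinyl-2,5-dihydrofuran-3-yl trifluoromethanesulfonate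
Product: 34 (1R)-1-[(1S,2S,6S)-6-acetoxy-2-{(R)-hydroxy[(2S)-4-methyl-5-oxo-2-vinyl-2,5-dihydrofuran-3-yl]methyl}-1,3-dimethylcyclohex-3-en-1-yl]-5-methylhex-5-en-1-yl butanoate
Conditions: CrCl2 (6 equiv), NiCl2 (2 mol %), degassed DMF, rt
Reagents that add atoms: none
Why: Nozaki–Hiyama–Kishi coupling: zerovalent nickel inserts into the enol triflate, transmetallation gives an ester-tolerant alkenylchromium, and Felkin–Anh addition to the aldehyde (quaternary C1 anti to the nucleophile, C11 next to the carbonyl oxygen) gives 9R.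

Step 26
Reactants: 34 (1R)-1-[(1S,2S,6S)-6-acetoxy-2-{(R)-hydroxy[(2S)-4-methyl-5-oxo-2-vinyl-2,5-dihydrofuran-3-yl]methyl}-1,3-dimethylcyclohex-3-en-1-yl]-5-methylhex-5-en-1-yl butanoate
Product: 35 (1S,2R,5Z,7S,9R,10S,14S)-14-acetoxy-2-butanoyloxy-9-hydroxybriara-5,8(17),11-trien-18,7-olide
Conditions: second-generation Hoveyda–Grubbs catalyst (H2IMes)Cl2Ru=CH(C6H4-2-O-i-Pr) (20 mol %, in portions), 1,4-benzoquinone (10 mol %), PhMe (1 mM), 80 °C
Reagents that add atoms: none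
Why: Ring-closing metathesis at high dilution: ruthenium loads on the C6 vinyl group and closes onto the 1,1-disubstituted C5 alkene; the trans-fused 10-membered ring should accept only the cis-in-ring (5Z) trisubstituted alkene, and the tetrasubstituted butenolide and ring alkenes are inert.

**Compound list**
1 | (Z)-but-2-ene-1,4-diol | OC/C=C\CO | starting material
2 | (Z)-1,4-bis[(4-methoxybenzyl)oxy]but-2-ene | COc1ccc(COC/C=C\COCc2ccc(OC)cc2)cc1 | intermediate
3 | 3,5-bis{[(4-methoxybenzyl)oxy]methyl}-1,2,4-trioxolane (secondary ozonide, cis/trans mixture) | COc1ccc(COCC2OOC(COCc3ccc(OC)cc3)O2)cc1 | intermediate (not isolated)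
4 | [(4-methoxybenzyl)oxy]acetaldehyde | COc1ccc(COCC=O)cc1 | intermediate
5 | ethyl (2Z)-4-[(4-methoxybenzyl)oxy]-2-methylbut-2-enoate | CCOC(=O)/C(C)=C\COCc1ccc(OC)cc1 | intermediate
6 | (2Z)-4-[(4-methoxybenzyl)oxy]-2-methylbut-2-en-1-ol (fragment C) | OC/C(C)=C\COCc1ccc(OC)cc1 | intermediate
7 | ethyl (3S)-4-chloro-3-hydroxybutanoate | CCOC(=O)C[C@H](O)CCl | starting material
8 | ethyl [(2S)-oxiran-2-yl]acetate | CCOC(=O)C[C@H]1CO1 | intermediate
9 | ethyl (3R)-3-hydroxy-6-methylhept-6-enoate | CCOC(=O)C[C@H](O)CCC(C)=C | intermediate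
10 | (3R)-3-hydroxy-6-methylhept-6-enoic acid | OC(=O)C[C@H](O)CCC(C)=C | intermediate
11 | (2Z)-4-[(4-methoxybenzyl)oxy]-2-methylbut-2-en-1-yl (3R)-3-hydroxy-6-methylhept-6-enoate | C=C(C)CC[C@@H](O)CC(=O)OC/C(C)=C\COCc1ccc(OC)cc1 | intermediate
12 | dilithium alkoxide-enolate of 11 (carbinol carbon cis to OLi) | C=C(C)CC[C@@H](O[Li])/C=C(\O[Li])OC/C(C)=C\COCc1ccc(OC)cc1 | intermediate (not isolated)
13 | (2R,3R)-3-hydroxy-2-{(2R)-1-[(4-methoxybenzyl)oxy]-3-methylbut-3-en-2-yl}-6-methylhept-6-enoic acid | C=C(C)CC[C@@H](O)[C@H](C(=O)O)[C@@H](COCc1ccc(OC)cc1)C(C)=C | intermediate (not isolated)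
14 | methyl (2R,3R)-3-hydroxy-2-{(2R)-1-[(4-methoxybenzyl)oxy]-3-methylbut-3-en-2-yl}-6-methylhept-6-enoate | C=C(C)CC[C@@H](O)[C@H](C(=O)OC)[C@@H](COCc1ccc(OC)cc1)C(C)=C | intermediate
15 | dilithium alkoxide-enolate of 14 | C=C(C)CC[C@@H](O[Li])/C(=C(\O[Li])OC)[C@@H](COCc1ccc(OC)cc1)C(C)=C | intermediate (not isolated)
16 | methyl (2S,3R)-3-hydroxy-2-{(2S)-1-[(4-methoxybenzyl)oxy]-3-methylbut-3-en-2-yl}-2,6-dimethylhept-6-enoate | C=C(C)CC[C@@H](O)[C@@](C)(C(=O)OC)[C@@H](COCc1ccc(OC)cc1)C(C)=C | intermediate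
17 | (2R,3R)-2-{(2S)-1-[(4-methoxybenzyl)oxy]-3-methylbut-3-en-2-yl}-2,6-dimethylhept-6-ene-1,3-diol | C=C(C)CC[C@@H](O)[C@@](C)(CO)[C@@H](COCc1ccc(OC)cc1)C(C)=C | intermediate
18 | (2S,3R)-3-hydroxy-2-{(2S)-1-[(4-methoxybenzyl)oxy]-3-methylbut-3-en-2-yl}-2,6-dimethylhept-6-enal | C=C(C)CC[C@@H](O)[C@@](C)(C=O)[C@@H](COCc1ccc(OC)cc1)C(C)=C | intermediate
19 | (2S,3R)-2-{(2S)-1-[(4-methoxybenzyl)oxy]-3-methylbut-3-en-2-yl}-2,6-dimethyl-1-oxohept-6-en-3-yl butanoate | CCCC(=O)O[C@H](CCC(C)=C)[C@@](C)(C=O)[C@@H](COCc1ccc(OC)cc1)C(C)=C | intermediate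
20 | O-diisopinocampheylboryl derivative (borinate) of 21 | CCCC(=O)O[C@H](CCC(C)=C)[C@@](C)([C@@H](OB([C@H]1[C@H](C)[C@H]2C[C@@H](C1)C2(C)C)[C@H]1[C@H](C)[C@H]2C[C@@H](C1)C2(C)C)CC=C)[C@@H](COCc1ccc(OC)cc1)C(C)=C | intermediate (not isolated)
21 | (4S,5R,6R)-4-hydroxy-5-{(2S)-1-[(4-methoxybenzyl)oxy]-3-methylbut-3-en-2-yl}-5,9-dimethyldeca-1,9-dien-6-yl butanoate | CCCC(=O)O[C@H](CCC(C)=C)[C@@](C)([C@@H](O)CC=C)[C@@H](COCc1ccc(OC)cc1)C(C)=C | intermediate
22 | (4S,5S,6R)-4-acetoxy-5-{(2S)-1-[(4-methoxybenzyl)oxy]-3-methylbut-3-en-2-yl}-5,9-dimethyldeca-1,9-dien-6-yl butanoate | CCCC(=O)O[C@H](CCC(C)=C)[C@@](C)([C@@H](OC(C)=O)CC=C)[C@@H](COCc1ccc(OC)cc1)C(C)=C | intermediate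
23 | (1R)-1-[(1S,2S,6S)-6-acetoxy-2-{[(4-methoxybenzyl)oxy]methyl}-1,3-dimethylcyclohex-3-en-1-yl]-5-methylhex-5-en-1-yl butanoate | CCCC(=O)O[C@H](CCC(C)=C)[C@]1(C)[C@@H](COCc2ccc(OC)cc2)C(C)=CC[C@@H]1OC(C)=O | intermediate
24 | (1R)-1-[(1S,2S,6S)-6-acetoxy-2-(hydroxymethyl)-1,3-dimethylcyclohex-3-en-1-yl]-5-methylhex-5-en-1-yl butanoate | CCCC(=O)O[C@H](CCC(C)=C)[C@]1(C)[C@@H](CO)C(C)=CC[C@@H]1OC(C)=O | intermediate
25 | (1R)-1-[(1S,2S,6S)-6-acetoxy-2-formyl-1,3-dimethylcyclohex-3-en-1-yl]-5-methylhex-5-en-1-yl butanoate (fragment A) | CCCC(=O)O[C@H](CCC(C)=C)[C@]1(C)[C@@H](C=O)C(C)=CC[C@@H]1OC(C)=O | intermediate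
26 | (3S)-3-hydroxyoxolan-2-one [(S)-α-hydroxy-γ-butyrolactone] | O[C@H]1CCOC1=O | starting material
27 | (2S)-2-hydroxy-4-(phenylselanyl)butanoic acid | OC(=O)[C@@H](O)CC[Se]c1ccccc1 | intermediate
28 | methyl (2S)-2-hydroxy-4-(phenylselanyl)butanoate | COC(=O)[C@@H](O)CC[Se]c1ccccc1 | intermediate
29 | methyl (2S)-4-(phenylselanyl)-2-(propanoyloxy)butanoate | CCC(=O)O[C@@H](CC[Se]c1ccccc1)C(=O)OC | intermediate
30 | (5S)-4-hydroxy-3-methyl-5-[2-(phenylselanyl)ethyl]furan-2(5H)-one | CC1=C(O)[C@H](CC[Se]c2ccccc2)OC1=O | intermediate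
31 | (2S)-4-methyl-5-oxo-2-[2-(phenylselanyl)ethyl]-2,5-dihydrofuran-3-yl trifluoromethanesulfonate | CC1=C(OS(=O)(=O)C(F)(F)F)[C@H](CC[Se]c2ccccc2)OC1=O | intermediate
32 | selenoxide of 31 (both configurations at selenium) | CC1=C(OS(=O)(=O)C(F)(F)F)[C@H](CC[Se](=O)c2ccccc2)OC1=O | intermediate (not isolated)
33 | (2S)-4-methyl-5-oxo-2-vinyl-2,5-dihydrofuran-3-yl trifluoromethanesulfonate (fragment B) | C=C[C@@H]1OC(=O)C(C)=C1OS(=O)(=O)C(F)(F)F | intermediate
34 | (1R)-1-[(1S,2S,6S)-6-acetoxy-2-{(R)-hydroxy[(2S)-4-methyl-5-oxo-2-vinyl-2,5-dihydrofuran-3-yl]methyl}-1,3-dimethylcyclohex-3-en-1-yl]-5-methylhex-5-en-1-yl butanoate | CCCC(=O)O[C@H](CCC(C)=C)[C@]1(C)[C@@H]([C@@H](O)C2=C(C)C(=O)O[C@H]2C=C)C(C)=CC[C@@H]1OC(C)=O | intermediate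
35 | (1S,2R,5Z,7S,9R,10S,14S)-14-acetoxy-2-butanoyloxy-9-hydroxybriara-5,8(17),11-trien-18,7-olide (CNP0293221.1) | CCCC(=O)O[C@@H]1CC/C(C)=C\[C@@H]2OC(=O)C(C)=C2[C@H](O)[C@H]2C(C)=CC[C@H](OC(C)=O)[C@@]21C | target

**Totals**
Total step count: 26.
Longest linear sequence: 17 steps (1–4, 8–18, 25, 26); the other lines are 16 steps (5–18, 25, 26) and 8 steps (19–26).

**Three steps most likely to fail**

Step 26 (10-membered RCM to a trisubstituted alkene). Risks are oligomerisation, a stalled catalyst on the hindered 1,1-disubstituted alkene, and strain in the trans-fused ring. The fallback sets out from 34 and comes back at 35. Dess–Martin oxidation of 34 gives the C9 ketone F1, which has a planar C9 and no free hydroxyl to bind ruthenium. Ring-closing metathesis of F1 under the step-26 conditions gives the macrocyclic 9-ketone F2, and Luche reduction (NaBH4, CeCl3·7H2O, MeOH, −78 °C) returns 35. The approach changes in that C9 is set after ring closure, by hydride delivery to the macrocycle; the facial selectivity is not predictable in advance, so any 9-epimer is re-oxidised to F2 and reduced instead with 2-methyl-CBS-oxazaborolidine (whichever enantiomer leads to 35) and catecholborane.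

Step 25 (Nozaki–Hiyama–Kishi coupling of an electron-poor enol triflate with a hindered, epimerisable aldehyde). Risks are sluggish addition, reduction of the triflate, nickel insertion into the allylic lactone C–O bond, and incomplete Felkin control. The fallback sets out from 25 and 33 and comes back at 34. Pinnick oxidation of 25 (NaClO2, NaH2PO4, 2-methylbut-2-ene, t-BuOH/H2O) gives the carboxylic acid F3. 1-Chloro-N,N,2-trimethylprop-1-enylamine converts F3 under neutral conditions into the acid chloride F4. Triflate 33 is stannylated (Me3SnSnMe3, Pd(PPh3)4, LiCl, THF, 60 °C) to the stannane F5. Stille acylation of F5 with F4 (Pd2(dba)3, tri(2-furyl)phosphine, PhMe, 50 °C) gives the ketone F1. Reduction of F1 with 2-methyl-CBS-oxazaborolidine (enantiomer chosen for the 9R alcohol) and catecholborane at −78 °C, with the butenolide as the large π substituent, should give 34; this opposes the Felkin bias of hydride addition, so the 9-epimer, if formed, is re-oxidised and recycled.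

Step 10 (Fráter–Seebach methylation to a quaternary carbon next to a tertiary one). Risks are incomplete dianion formation and low conversion or selectivity on the crowded enolate. The fallback sets out from 13 (isolated after the rearrangement of step 9 instead of being esterified) and comes back at 17. Acetalisation of 13 with pivalaldehyde (PPTS, CH2Cl2, reflux, water removal) gives the cis-2-tert-butyl-1,3-dioxan-4-one F6. Its lithium enolate (LiN(i-Pr)2, THF, −78 °C) is methylated by MeI trans to the C6 side chain and the tert-butyl group (Seebach dioxanone alkylation, same facial sense as the chelate) to give F7. LiAlH4 opens F7 directly to diol 17.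

**Further compounds**
F1 | step 26 | (1R)-1-[(1S,2S,6S)-6-acetoxy-1,3-dimethyl-2-{[(2S)-4-methyl-5-oxo-2-vinyl-2,5-dihydrofuran-3-yl]carbonyl}cyclohex-3-en-1-yl]-5-methylhex-5-en-1-yl butanoate | CCCC(=O)O[C@H](CCC(C)=C)[C@]1(C)[C@@H](C(=O)C2=C(C)C(=O)O[C@H]2C=C)C(C)=CC[C@@H]1OC(C)=O
F2 | step 26 | (1S,2R,5Z,7S,10S,14S)-14-acetoxy-2-butanoyloxy-9-oxobriara-5,8(17),11-trien-18,7-olide | CCCC(=O)O[C@@H]1CC/C(C)=C\[C@@H]2OC(=O)C(C)=C2C(=O)[C@H]2C(C)=CC[C@H](OC(C)=O)[C@@]21C
F3 | step 25 | (1S,5S,6S)-5-acetoxy-6-[(1R)-1-(butanoyloxy)-5-methylhex-5-en-1-yl]-2,6-dimethylcyclohex-2-ene-1-carboxylic acid | CCCC(=O)O[C@H](CCC(C)=C)[C@]1(C)[C@@H](C(=O)O)C(C)=CC[C@@H]1OC(C)=O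
F4 | step 25 | (1S,5S,6S)-5-acetoxy-6-[(1R)-1-(butanoyloxy)-5-methylhex-5-en-1-yl]-2,6-dimethylcyclohex-2-ene-1-carbonyl chloride | CCCC(=O)O[C@H](CCC(C)=C)[C@]1(C)[C@@H](C(Cl)=O)C(C)=CC[C@@H]1OC(C)=O
F5 | step 25 | (5S)-3-methyl-4-(trimethylstannyl)-5-vinylfuran-2(5H)-one | C=C[C@@H]1OC(=O)C(C)=C1[Sn](C)(C)C
F6 | step 10 | (2R,5R,6R)-2-tert-butyl-5-{(2R)-1-[(4-methoxybenzyl)oxy]-3-methylbut-3-en-2-yl}-6-(3-methylbut-3-en-1-yl)-1,3-dioxan-4-one | O1[C@@H](C(C)(C)C)OC(=O)[C@H]([C@@H](COCc2ccc(OC)cc2)C(C)=C)[C@H]1CCC(C)=C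
F7 | step 10 | (2R,5S,6R)-2-tert-butyl-5-{(2S)-1-[(4-methoxybenzyl)oxy]-3-methylbut-3-en-2-yl}-5-methyl-6-(3-methylbut-3-en-1-yl)-1,3-dioxan-4-one | O1[C@@H](C(C)(C)C)OC(=O)[C@@](C)([C@@H](COCc2ccc(OC)cc2)C(C)=C)[C@H]1CCC(C)=C
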